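Whoever ran Monday's and Tuesday's flasks left me two sets of readings and the new recipes below, and I wanted to know how far each new flask would get in its time.

in all of them: substrate 23 mM
- Monday's: partner 23 mM; temperature 1 °C; run made earlier
- Tuesday's: partner 35 mM; temperature 26 °C; run made earlier
- cedar: partner 16.1 mM; temperature 20 °C; time 2.5 min
- alder: partner 16.1 mM; temperature 5 °C; time 2.5 min
- oak: partner 16.1 mM; temperature −10 °C; time 2.5 min
- maple: partner 16.1 mM; temperature 35 °C; time 2.5 min

| run | time / min | target / % | substrate / % |
|---|---|---|---|
| Monday's | 0.500 | 13.9 | 88.2 |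
| Monday's | 1.50 | 25.1 | 73.4 |
| Monday's | 3.00 | 30.0 | 66.0 |
| Monday's | 5.00 | 28.1 | 63.8 |
| Monday's | 6.00 | 28.4 | 65.7 |
| Tuesday's | 0.200 | 27.0 | 71.9 |
| Tuesday's | 0.667 | 29.4 | 69.3 |
| Tuesday's | 1.33 | 28.5 | 68.5 |
| Tuesday's | 2.00 | 31.2 | 68.8 |
| Tuesday's | 2.50 | 29.5 | 67.1 |

(each reading ± 1 percentage point)

- the numbers in the tables scatter by 1 percentage point (one standard deviation)

* the flask that comes out highest in amount of target, in percent of the substrate charged, or "all alike" when all lie within 1.5 percentage points (cedar / alder / oak / maple / all alike)
* target at the end, in percent of the substrate charged, cedar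
* target at the end, in percent of the substrate charged, alder
* target at the end, in percent of the substrate charged, oak
* target at the end, in percent of the substrate charged, maple

Target went flat at about 28.8% on Monday and 29.6% on Tuesday. Substrate still stood at 65.7% at Monday's last reading, so I took partner to be the limiting reagent. That gave me a share φ, target made per partner charged: 28.8% on Monday, 19.5% on Tuesday.

Next came the clock. If the gap to the plateau shrinks steadily at rate λ, the first readings give 1.32 min⁻¹ on Monday and 12.1 min⁻¹ on Tuesday. I assumed a fixed factor per degree for both λ and φ, which put oak at λ = 0.496 min⁻¹. Its unfinished fraction, u = exp(−λt), the part of the partner still unused at time t, came to 28.9%.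

Putting that back into the share, with 34.3% for oak, gave oak 17.0%. Alder, with λ = 1.88 min⁻¹, finishes and gave 18.8%. Cedar gave 15.0% and maple 11.8%. So I called alder highest.

The weak link was Tuesday's λ, which rests on a remainder of 2.6 percentage points against a scatter of 1 point. I went round again with that remainder larger or smaller by a factor 2, and oak moved between 16.1% and 18.3%. I kept the number.

The forecast, from someone who saw the same two runs, named alder, with cedar 16.8%, alder 20.3%, oak 17.3% and maple 13.8%, and it began from another reading than mine: “The plateau is reached while substrate and partner both remain”.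

The flasks gave cedar 21.7%, alder 24.8%, oak 16.8% and maple 19.1%, so alder came out highest.

    substrate + partner → target, rate k1*[substrate]*[partner]^0.5 (k = 0.220 M⁻⁰·⁵ s⁻¹, Ea = 60.0 kJ mol⁻¹)
    2 partner → self-condensation product (k = 2.20 M⁻¹ s⁻¹, Ea = 57.0 kJ mol⁻¹)
    partner → decomposed reagent (k = 0.0830 s⁻¹, Ea = 79.0 kJ mol⁻¹)
    target ⇌ isomer of the product (K = 0.110, k = 0.00850 s⁻¹, Ea = 74.0 kJ mol⁻¹, ΔH = −24.0 kJ mol⁻¹)
    (constants at 20 °C)

My shares ran low for cedar, alder and maple: alder turned 35.4% of its partner into target. Oak's 16.8% is held down in part by the short run, acting together with the consumption of partner: oak run to 25.0 min gives 25.2%, and oak at its own time with the consumption of partner taken away gives 21.9%. At 2.50 min oak still held 31% of its partner against my u of 28.9%. The same clock, for alder read at 40 s, gives u = 28.6%, and that flask held 21% of its partner.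

(The runs come from a simulation for substances that don't exist; scatter was added.)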